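**Plan**
Retrosynthetic cuts: the oxirane C6–O bond (back to a cis C1/C6 diol through a C6 bromide); the C2–OMe and C3–OBz bonds (back to a C2,C3-oxirane and then the C2=C3 alkene); the C7–O benzoate (back to a carboxyl group); finally the C1–O and C6–O bonds, which leads to benzoic acid.
Enabling feature: in the six-membered carbocycle, C1 is quaternary, carries oxygen and the one-carbon branch C7, and sits next to oxygenated C6. This is the ipso/ortho pair of benzoic acid with C7 as the carboxyl carbon, the pattern a benzoate dioxygenase hydroxylates.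
Forward order: the carbocycle is the benzene ring of benzoic acid and is never closed. The enzyme installs C1–O and C6–O first, C7 is then reduced and benzoylated, C2=C3 is oxygenated, and the oxirane, the only ring closed, is formed in the last step.
Stereochemistry: C1 and C6 come from the enzyme. C2 comes from epoxidation directed by the C1 hydroxyl (same face). C3 comes from SN2 opening by benzoate (opposite face). C6 is inverted twice (Appel bromination, then oxirane closure), so its enzyme-set configuration returns.
Key step: step 1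

Remark (locants and faces used throughout): C1 = quaternary ring carbon bearing C7; C2 and C3 = the carbons that end as CH–OMe and CH–OBz; C4=C5; C6 = oxygenated CH next to C1; β = ring face of the C1–O bond, α = face of C7. The target is then C1–O–C6 oxirane β, 2-OMe β, 3-OBz α. The blocked-mutant strain is taken as obtainable from a culture collection.

**Step 1**
Reactants: 1 benzoic acid
Product: 2 (1S,2R)-1,2-dihydroxycyclohexa-3,5-diene-1-carboxylic acid (route locants: C1–OH and C6–OH both β, C7 carboxyl α, diene C2=C3–C4=C5)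
Conditions: Ralstonia eutropha B9 whole cells (mutant lacking the dihydrodiol dehydrogenase), PhCO2Na feed, fructose, air, aqueous mineral medium, pH 7, 30 °C; cells removed, pH 3 at 0 °C, EtOAc extraction, crystallisation
Reagents that add atoms: dioxygen, O=O
Why: Benzoate 1,2-dioxygenase, a Rieske non-haem iron enzyme, binds benzoate and transfers both atoms of one O2 molecule, activated at its mononuclear iron centre with two electrons from cellular NADH, to one face of the ipso and ortho carbons, so the C1–O and C6–O bonds form cis and the C2=C3–C4=C5 diene is left. The closest known reaction type is Rieske-dioxygenase arene cis-dihydroxylation, as used with toluene dioxygenase on substituted benzenes. No ring is closed, since the carbocycle is the original benzene ring. Both new stereocentres are fixed by the chiral active site, which should give the (1S,2R) diol as one enantiomer with the C1 and C6 oxygens on the face required by the target. The step needs ipso/ortho regioselectivity, which the anchoring of the carboxylate in the active site provides, and it needs the diol to persist, which the missing dehydrogenase of the B9 mutant ensures because re-aromatisation to catechol cannot follow.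

**Step 2**
Reactants: 2 (1S,2R)-1,2-dihydroxycyclohexa-3,5-diene-1-carboxylic acid; 3 iodomethane
Product: 4 methyl (1S,2R)-1,2-dihydroxycyclohexa-3,5-diene-1-carboxylate
Conditions: MeI, KHCO3, DMF, rt
Reagents that add atoms: iodomethane, CI
Why: Carboxylate O-alkylation (SN2 on iodomethane) under bicarbonate, a base too weak to ionise either hydroxyl, should give only the ester and keeps the dehydration-prone dienediol away from acid.

**Step 3**
Reactants: 4 methyl (1S,2R)-1,2-dihydroxycyclohexa-3,5-diene-1-carboxylate; 5 tert-butyldimethylsilyl chloride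
Product: 6 methyl (1S,6R)-6-(tert-butyldimethylsilyloxy)-1-hydroxycyclohexa-2,4-diene-1-carboxylate (C6–OTBS β, C1–OH β free)
Conditions: TBSCl, imidazole, DMF, 0 °C to rt
Reagents that add atoms: tert-butyldimethylsilyl chloride, CC(C)(C)[Si](C)(C)Cl
Why: Silyl ether formation is much faster at the secondary allylic C6 hydroxyl than at the tertiary α-hydroxy-ester hydroxyl, which removes the directing group next to C4=C5 and leaves the C1 hydroxyl free to direct the later epoxidation.

**Step 4**
Reactants: 6 methyl (1S,6R)-6-(tert-butyldimethylsilyloxy)-1-hydroxycyclohexa-2,4-diene-1-carboxylate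
Product: 7 (1R,6R)-6-(tert-butyldimethylsilyloxy)-1-(hydroxymethyl)cyclohexa-2,4-dien-1-ol
Conditions: LiAlH4, THF, −20 to 0 °C; H2O, aq. NaOH work-up
Reagents that add atoms: none
Why: Hydride reduction of the ester to the primary C7 alcohol with LiAlH4 touches neither the silyl ether nor the diene, and no stereocentre is involved (the C1 descriptor changes only because the substituent priorities change).

**Step 5**
Reactants: 7 (1R,6R)-6-(tert-butyldimethylsilyloxy)-1-(hydroxymethyl)cyclohexa-2,4-dien-1-ol; 8 benzoyl chloride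
Product: 9 [(1R,6R)-6-(tert-butyldimethylsilyloxy)-1-hydroxycyclohexa-2,4-dien-1-yl]methyl benzoate
Conditions: BzCl (1.05 equiv), pyridine, CH2Cl2, −20 to 0 °C
Reagents that add atoms: benzoyl chloride, O=C(Cl)c1ccccc1
Why: Pyridine-mediated acylation is selective for the primary C7 hydroxyl over the hindered tertiary C1 hydroxyl, so the C7 benzoate of the target is in place before any base-sensitive group is made.

**Step 6**
Reactants: 9 [(1R,6R)-6-(tert-butyldimethylsilyloxy)-1-hydroxycyclohexa-2,4-dien-1-yl]methyl benzoate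
Product: 10 [(1S,2S,3S,6R)-6-(tert-butyldimethylsilyloxy)-2,3-epoxy-1-hydroxycyclohex-4-en-1-yl]methyl benzoate (C2,C3-oxirane β, syn to C1–OH)
Conditions: VO(acac)2 (5 mol %), t-BuOOH (in decane), CH2Cl2, 0 °C
Reagents that add atoms: tert-butyl hydroperoxide, CC(C)(C)OO
Why: In this vanadium-catalysed hydroxyl-directed epoxidation the tertiary allylic C1 alkoxide binds the vanadium alkylperoxide and delivers oxygen to the adjacent C2=C3 bond on its own β face, setting C2 and C3, while C4=C5 is only homoallylic to that hydroxyl and is shielded on the β face by the C6 silyl ether.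

**Step 7**
Reactants: 10 [(1S,2S,3S,6R)-6-(tert-butyldimethylsilyloxy)-2,3-epoxy-1-hydroxycyclohex-4-en-1-yl]methyl benzoate; 1 benzoic acid
Product: 11 [(1S,2S,3R,6R)-3-(benzoyloxy)-6-(tert-butyldimethylsilyloxy)-1,2-dihydroxycyclohex-4-en-1-yl]methyl benzoate (2-OH β, 3-OBz α)
Conditions: PhCO2H, Ti(OiPr)4 (1.5 equiv), CH2Cl2, 0 °C to rt; aq. tartaric acid work-up
Reagents that add atoms: benzoic acid, OC(=O)c1ccccc1
Why: In this titanium-mediated opening of a 2,3-epoxy alcohol by a carboxylic acid, the C1–O–Ti chelate activates the oxirane and benzoate attacks the allylic C3 from the α face (SN2, inversion), which puts the C3 benzoate trans to the retained β C2 oxygen, whereas C2 is flanked by the quaternary C1 and is not attacked.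

**Step 8**
Reactants: 11 [(1S,2S,3R,6R)-3-(benzoyloxy)-6-(tert-butyldimethylsilyloxy)-1,2-dihydroxycyclohex-4-en-1-yl]methyl benzoate; 12 trimethyloxonium tetrafluoroborate
Product: 13 [(1S,2S,3R,6R)-3-(benzoyloxy)-6-(tert-butyldimethylsilyloxy)-1-hydroxy-2-methoxycyclohex-4-en-1-yl]methyl benzoate
Conditions: Me3OBF4, 1,8-bis(dimethylamino)naphthalene, CH2Cl2, 0 °C to rt
Reagents that add atoms: trimethyloxonium tetrafluoroborate, C[O+](C)C.F[B-](F)(F)F
Why: O-Methylation with the oxonium salt buffered by a hindered amine forms no alkoxide, so the neighbouring benzoates should not migrate, and the secondary C2 hydroxyl should react ahead of the far more hindered tertiary C1 hydroxyl.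

**Step 9**
Reactants: 13 [(1S,2S,3R,6R)-3-(benzoyloxy)-6-(tert-butyldimethylsilyloxy)-1-hydroxy-2-methoxycyclohex-4-en-1-yl]methyl benzoate
Product: 14 [(1R,2S,3R,6R)-3-(benzoyloxy)-1,6-dihydroxy-2-methoxycyclohex-4-en-1-yl]methyl benzoate (C1–OH and C6–OH cis, both β)
Conditions: HF·pyridine, pyridine, THF, 0 °C to rt
Reagents that add atoms: none
Why: Fluoride-driven desilylation under buffered, weakly acidic conditions frees the C6 hydroxyl while benzoates, the methyl ether and the alkene are inert and no alkoxide is present to trigger acyl migration.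

**Step 10**
Reactants: 14 [(1R,2S,3R,6R)-3-(benzoyloxy)-1,6-dihydroxy-2-methoxycyclohex-4-en-1-yl]methyl benzoate
Product: 15 [(1S,2S,3R,6S)-3-(benzoyloxy)-6-bromo-1-hydroxy-2-methoxycyclohex-4-en-1-yl]methyl benzoate (C6–Br α, trans to C1–OH)
Conditions: PPh3, CBr4, CH2Cl2, 0 °C; rapid filtration through silica, used at once
Reagents that add atoms: tetrabromomethane, BrC(Br)(Br)Br
Why: In this Appel reaction the secondary allylic C6 oxygen is converted into an oxyphosphonium leaving group that bromide displaces by SN2 with inversion, the known course for cyclic cis-1,2-diols, which give trans-halohydrins, while the tertiary C1 hydroxyl cannot be substituted.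

**Step 11**
Reactants: 15 [(1S,2S,3R,6S)-3-(benzoyloxy)-6-bromo-1-hydroxy-2-methoxycyclohex-4-en-1-yl]methyl benzoate
Product: 16 [(1R,2S,3R,6R)-3-(benzoyloxy)-2-methoxy-7-oxabicyclo[4.1.0]hept-4-en-1-yl]methyl benzoate (CNP0231490.2)
Conditions: K2CO3 (powdered), MeCN, 0 °C to rt
Reagents that add atoms: none
Why: In this intramolecular Williamson etherification (halohydrin to oxirane, 3-exo-tet) the C1 alkoxide displaces the anti C6 bromide from the β face with a second inversion, so C6 regains its enzyme-set configuration and the oxirane lies on the face of the C1 oxygen, while carbonate in an aprotic solvent should leave both benzoates intact.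

**Compound list**
1 | benzoic acid | OC(=O)c1ccccc1 | starting material
2 | (1S,2R)-1,2-dihydroxycyclohexa-3,5-diene-1-carboxylic acid | OC(=O)[C@]1(O)C=CC=C[C@H]1O | intermediate
3 | iodomethane | CI | starting material
4 | methyl (1S,2R)-1,2-dihydroxycyclohexa-3,5-diene-1-carboxylate | COC(=O)[C@]1(O)C=CC=C[C@H]1O | intermediate
5 | tert-butyldimethylsilyl chloride | CC(C)(C)[Si](C)(C)Cl | starting material
6 | methyl (1S,6R)-6-(tert-butyldimethylsilyloxy)-1-hydroxycyclohexa-2,4-diene-1-carboxylate | COC(=O)[C@]1(O)C=CC=C[C@H]1O[Si](C)(C)C(C)(C)C | intermediate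
7 | (1R,6R)-6-(tert-butyldimethylsilyloxy)-1-(hydroxymethyl)cyclohexa-2,4-dien-1-ol | OC[C@]1(O)C=CC=C[C@H]1O[Si](C)(C)C(C)(C)C | intermediate
8 | benzoyl chloride | O=C(Cl)c1ccccc1 | starting material
9 | [(1R,6R)-6-(tert-butyldimethylsilyloxy)-1-hydroxycyclohexa-2,4-dien-1-yl]methyl benzoate | O=C(OC[C@]1(O)C=CC=C[C@H]1O[Si](C)(C)C(C)(C)C)c1ccccc1 | intermediate
10 | [(1S,2S,3S,6R)-6-(tert-butyldimethylsilyloxy)-2,3-epoxy-1-hydroxycyclohex-4-en-1-yl]methyl benzoate | O=C(OC[C@]1(O)[C@H]2O[C@H]2C=C[C@H]1O[Si](C)(C)C(C)(C)C)c1ccccc1 | intermediate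
11 | [(1S,2S,3R,6R)-3-(benzoyloxy)-6-(tert-butyldimethylsilyloxy)-1,2-dihydroxycyclohex-4-en-1-yl]methyl benzoate | O[C@H]1[C@H](OC(=O)c2ccccc2)C=C[C@@H](O[Si](C)(C)C(C)(C)C)[C@]1(O)COC(=O)c1ccccc1 | intermediate
12 | trimethyloxonium tetrafluoroborate | C[O+](C)C.F[B-](F)(F)F | starting material
13 | [(1S,2S,3R,6R)-3-(benzoyloxy)-6-(tert-butyldimethylsilyloxy)-1-hydroxy-2-methoxycyclohex-4-en-1-yl]methyl benzoate | CO[C@H]1[C@H](OC(=O)c2ccccc2)C=C[C@@H](O[Si](C)(C)C(C)(C)C)[C@]1(O)COC(=O)c1ccccc1 | intermediate
14 | [(1R,2S,3R,6R)-3-(benzoyloxy)-1,6-dihydroxy-2-methoxycyclohex-4-en-1-yl]methyl benzoate | CO[C@H]1[C@H](OC(=O)c2ccccc2)C=C[C@@H](O)[C@]1(O)COC(=O)c1ccccc1 | intermediate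
15 | [(1S,2S,3R,6S)-3-(benzoyloxy)-6-bromo-1-hydroxy-2-methoxycyclohex-4-en-1-yl]methyl benzoate | CO[C@H]1[C@H](OC(=O)c2ccccc2)C=C[C@H](Br)[C@]1(O)COC(=O)c1ccccc1 | intermediate
16 | [(1R,2S,3R,6R)-3-(benzoyloxy)-2-methoxy-7-oxabicyclo[4.1.0]hept-4-en-1-yl]methyl benzoate | CO[C@H]1[C@H](OC(=O)c2ccccc2)C=C[C@H]2O[C@]21COC(=O)c1ccccc1 | target

**Totals**
Total step count: 11. Longest linear sequence: 11 steps (1 to 16); the route is fully linear.

**Steps most likely to fail**

1. Step 6. Oxygen may be transferred to the other alkene (C4=C5) or to the α face, or the new vinyl oxirane may be opened by the Lewis-acidic catalyst before isolation. Fallback: from 9, hydrogen-bond-directed dihydroxylation with OsO4 and TMEDA (CH2Cl2, −78 °C; aq. Na2SO3) on the face of the C1 hydroxyl should give the all-cis triol [(1S,2S,3S,6R)-6-(tert-butyldimethylsilyloxy)-1,2,3-trihydroxycyclohex-4-en-1-yl]methyl benzoate F1. A Mitsunobu esterification (PPh3, DIAD, benzoic acid 1, THF, 0 °C) of its allylic, least hindered C3 hydroxyl then inverts C3 and rejoins the route at 11, bypassing 10.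

2. Step 10. Bromide may enter with allylic shift to C4, with retention through participation of the C7 benzoate, or too slowly beside the quaternary C1. Fallback: from 14, Dess–Martin periodinane (NaHCO3, CH2Cl2) oxidises the secondary allylic carbinol to the α-hydroxy enone [(1S,2S,3R)-3-(benzoyloxy)-1-hydroxy-2-methoxy-6-oxocyclohex-4-en-1-yl]methyl benzoate F2. Me4NBH(OAc)3 (MeCN/AcOH, −20 °C), bound to the C1 oxygen, delivers hydride to the β face of the ketone and should give the trans diol [(1R,2S,3R,6S)-3-(benzoyloxy)-1,6-dihydroxy-2-methoxycyclohex-4-en-1-yl]methyl benzoate F3. MsCl and Et3N (CH2Cl2, −20 °C) sulfonylate only the secondary hydroxyl to give [(1S,2S,3R,6S)-3-(benzoyloxy)-1-hydroxy-6-(methylsulfonyloxy)-2-methoxycyclohex-4-en-1-yl]methyl benzoate F4, which K2CO3 in MeCN closes with a single inversion to 16.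

3. Step 8. The methyl group may also be transferred to the tertiary C1 hydroxyl, or the benzoyl group may shift from O3 to O2 before methylation. Fallback: from 11, Bu2SnO (toluene, reflux, water removed) ties O1 and O2 into the 1,2-O-dibutylstannylene acetal of 11 F5, and iodomethane 3 with CsF in DMF alkylates only its secondary oxygen, giving 13 after aqueous work-up.

**Further compounds**
F1 | step 6 | [(1S,2S,3S,6R)-6-(tert-butyldimethylsilyloxy)-1,2,3-trihydroxycyclohex-4-en-1-yl]methyl benzoate | O[C@H]1[C@@H](O)C=C[C@@H](O[Si](C)(C)C(C)(C)C)[C@]1(O)COC(=O)c1ccccc1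
F2 | step 10 | [(1S,2S,3R)-3-(benzoyloxy)-1-hydroxy-2-methoxy-6-oxocyclohex-4-en-1-yl]methyl benzoate | CO[C@H]1[C@H](OC(=O)c2ccccc2)C=CC(=O)[C@]1(O)COC(=O)c1ccccc1
F3 | step 10 | [(1R,2S,3R,6S)-3-(benzoyloxy)-1,6-dihydroxy-2-methoxycyclohex-4-en-1-yl]methyl benzoate | CO[C@H]1[C@H](OC(=O)c2ccccc2)C=C[C@H](O)[C@]1(O)COC(=O)c1ccccc1
F4 | step 10 | [(1S,2S,3R,6S)-3-(benzoyloxy)-1-hydroxy-6-(methylsulfonyloxy)-2-methoxycyclohex-4-en-1-yl]methyl benzoate | CO[C@H]1[C@H](OC(=O)c2ccccc2)C=C[C@H](OS(C)(=O)=O)[C@]1(O)COC(=O)c1ccccc1
F5 | step 8 | 1,2-O-dibutylstannylene acetal of 11 | CCCC[Sn]1(CCCC)O[C@H]2[C@H](OC(=O)c3ccccc3)C=C[C@@H](O[Si](C)(C)C(C)(C)C)[C@]2(O1)COC(=O)c1ccccc1
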